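The benzenoid ring of the coumarin is built rather than bought: disconnecting C6–C7 and C8–C8a splits the core into 5-ethenyl-2H-pyran-2-one and a methoxy ynone. The key step exploits the contiguous O1 / C8-acyl / C7-OMe array on ring carbons C8a, C8 and C7, which maps onto a 1-oxygenated diene (the vinyl group plus the pyranone C5=C6 bond) and a push-pull alkyne. One [4+2] cycloaddition, with DDQ dehydrogenation in the same flask, closes the carbocycle and sets the 7,8-pattern with the lactone ring already in place. Riley oxidation of the side-chain methylene and enolate O-acylation with 3-methylbut-2-enoyl chloride finish the enol ester.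

Key step: step 4

Remark on the chemistry: the target has no stereocentre and no stereogenic double bond; carbinol 7 and cycloadduct 9 are racemic and both centres are removed by oxidation, so no stereocontrol is needed.

Step 1
Reactants: 1 5-bromo-2H-pyran-2-one; 2 tributyl(ethenyl)stannane
Product: 3 5-ethenyl-2H-pyran-2-one
Conditions: Pd(PPh3)4 (5 mol %), BHT (cat.), toluene, 100 °C
Reagents that add atoms: none
Why: Stille cross-coupling: zerovalent palladium inserts into the C5–Br bond of the bromopyranone and the vinyl group is transferred from tin under neutral, base-free conditions that leave the lactone untouched, while the radical inhibitor guards the polymerisable vinylpyranone.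

Step 2
Reactants: 4 2-chloro-1,1-dimethoxyethane (chloroacetaldehyde dimethyl acetal); 5 3-methylbutanal (isovaleraldehyde)
Product: 7 1-methoxy-5-methylhex-1-yn-3-ol (racemic), via lithium methoxyacetylide 6 (not isolated)
Conditions: LiNEt2 (from Et2NH, n-BuLi; 3.1 equiv), THF, 0 °C; then 5, −78 to 0 °C; cold H2O work-up
Reagents that add atoms: none
Why: Twofold base-induced elimination (MeOH, then HCl) from the chloro acetal and deprotonation give the lithium alkoxyacetylide, which adds 1,2 to the aldehyde (acetylide addition to a carbonyl group); the carbinol centre forms without control as a racemate and is removed in step 3, and the basic aqueous work-up avoids acid-induced Meyer–Schuster rearrangement of the ynol ether carbinol.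

Step 3
Reactants: 7 1-methoxy-5-methylhex-1-yn-3-ol
Product: 8 1-methoxy-5-methylhex-1-yn-3-one
Conditions: activated MnO2 (excess), CH2Cl2, rt
Reagents that add atoms: none
Why: Oxidation of a propargylic alcohol with activated MnO2 is heterogeneous, neutral and anhydrous, so the acid- and water-sensitive ynol ether should survive and the ynone should be obtained by filtration and evaporation.

Step 4
Reactants: 3 5-ethenyl-2H-pyran-2-one (freshly prepared); 8 1-methoxy-5-methylhex-1-yn-3-one (1.5 equiv)
Product: 10 7-methoxy-8-(3-methylbutanoyl)-2H-chromen-2-one, via dihydrocoumarin cycloadduct 9 (not isolated)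
Conditions: toluene (1 M), BHT (cat.), 100 °C, sealed tube; then DDQ (1.1 equiv), 0 °C to rt
Reagents that add atoms: none
Why: Proposed new method: the vinyl group and the C5=C6 enol-ester bond of 3 should act together as a 1-acyloxy-1,3-diene in a concerted but asynchronous [4+2] cycloaddition with the push-pull ynone 8, the closest known reaction type being the Diels–Alder reaction of vinylchromones, vinylcoumarins and vinylpyranones with acetylenic dienophiles followed by dehydrogenation. The carbocyclic ring is closed by the intermolecular cycloaddition itself, which forms C6–C7 and C8–C8a in one suprafacial event and gives the 1,4-cyclohexadiene 9 (7-methoxy-8-(3-methylbutanoyl)-6,8a-dihydro-2H-chromen-2-one). The regiochemistry that is needed should follow from polarity matching: the nucleophilic vinyl CH2 terminus, which carries the largest HOMO coefficient of the oxygenated diene, bonds first to the electrophilic MeO-bearing beta carbon of the ynone while the developing positive charge is stabilised at pyranone C6 by the ring oxygen, so the methoxy group ends at C7 and the acyl group at C8. Periselectivity is also needed and is expected because the electron-poor endocyclic C3–C6 diene of a 2-pyranone engages alkynes only at clearly higher temperature, whereas the exocyclic diene is unhindered and reaches the s-cis geometry freely. The only new stereocentre, C8a of 9, forms racemic without control and is erased when DDQ removes hydride from C8a (a position stabilised by the vinylogous C7 methoxy group) and a proton leaves C6. Oxidising in the same flask under neutral conditions should keep 9 from aromatising in the other direction, by ionisation of the C8a carboxylate, and the methyl ynol ether cannot fragment by a retro-ene path at this temperature.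

Step 5
Reactants: 10 7-methoxy-8-(3-methylbutanoyl)-2H-chromen-2-one
Product: 11 1-(7-methoxy-2-oxo-2H-chromen-8-yl)-3-methylbutane-1,2-dione
Conditions: SeO2 (1.3 equiv), 1,4-dioxane/H2O (20:1), 100 °C
Reagents that add atoms: selenium dioxide, O=[Se]=O
Why: Riley oxidation: the alpha-methylene is the only enolisable position of the aryl ketone, its enol attacks SeO2 and the selenium ester collapses to the 1,2-diketone, while the coumarin nucleus offers no allylic or enolisable C–H and a small excess of oxidant limits further attack at the hindered isopropyl methine.

Step 6
Reactants: 11 1-(7-methoxy-2-oxo-2H-chromen-8-yl)-3-methylbutane-1,2-dione; 12 3-methylbut-2-enoyl chloride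
Product: 14 kimcuongin, 1-(7-methoxy-2-oxo-2H-chromen-8-yl)-3-methyl-1-oxobut-2-en-2-yl 3-methylbut-2-enoate, via potassium enolate 13 (not isolated)
Conditions: KN(SiMe3)2 (1.05 equiv), THF, −78 °C; then 12 (1.2 equiv), −78 to 0 °C
Reagents that add atoms: none
Why: Enolate O-acylation: the diketone has a single acidic C–H, so the silylamide base should give one tetrasubstituted potassium enolate, which the hard acid chloride should take at oxygen because carbon attack would build a quaternary centre between two carbonyl groups, and the absence of a tertiary amine prevents vinylketene formation from 12 and thereby deconjugation of the 3-methylbut-2-enoyl group.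

Compound list
1 | 5-bromo-2H-pyran-2-one | O=c1ccc(Br)co1 | starting material
2 | tributyl(ethenyl)stannane | C=C[Sn](CCCC)(CCCC)CCCC | starting material
3 | 5-ethenyl-2H-pyran-2-one | C=CC1=COC(=O)C=C1 | intermediate
4 | 2-chloro-1,1-dimethoxyethane | COC(CCl)OC | starting material
5 | 3-methylbutanal | CC(C)CC=O | starting material
6 | lithium methoxyacetylide (formed and consumed in the flask) | [Li+].[C-]#COC | intermediate
7 | 1-methoxy-5-methylhex-1-yn-3-ol (racemic) | COC#CC(O)CC(C)C | intermediate
8 | 1-methoxy-5-methylhex-1-yn-3-one | COC#CC(=O)CC(C)C | intermediate
9 | 7-methoxy-8-(3-methylbutanoyl)-6,8a-dihydro-2H-chromen-2-one (racemic; formed and consumed in the flask) | COC1=C(C(=O)CC(C)C)C2OC(=O)C=CC2=CC1 | intermediate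
10 | 7-methoxy-8-(3-methylbutanoyl)-2H-chromen-2-one | COc1ccc2ccc(=O)oc2c1C(=O)CC(C)C | intermediate
11 | 1-(7-methoxy-2-oxo-2H-chromen-8-yl)-3-methylbutane-1,2-dione | COc1ccc2ccc(=O)oc2c1C(=O)C(=O)C(C)C | intermediate
12 | 3-methylbut-2-enoyl chloride | CC(C)=CC(Cl)=O | starting material
13 | potassium 1-(7-methoxy-2-oxo-2H-chromen-8-yl)-3-methyl-1-oxobut-2-en-2-olate (formed and consumed in the flask) | COc1ccc2ccc(=O)oc2c1C(=O)C([O-])=C(C)C.[K+] | intermediate
14 | kimcuongin | COc1ccc2ccc(=O)oc2c1C(=O)C(OC(=O)C=C(C)C)=C(C)C | target

Total step count: 6
Longest linear sequence: 5 steps (steps 2, 3, 4, 5 and 6, from 4 to 14)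

Steps most likely to fail

1. Step 4 (cycloaddition and dehydrogenation, the step that goes beyond known chemistry). The push-pull alkyne may be too sluggish, so that the vinylpyranone dimerises or polymerises first. Cycloaddition may also take place through the endocyclic pyranone diene with loss of CO2, or the adduct may aromatise by ionisation of the C8a–O bond before the oxidant acts. The fallback gives up the benzannulation and uses known chemistry only; it sets out from isovaleraldehyde 5 and comes back at 10. Pinnick oxidation (NaClO2, NaH2PO4, 2-methylbut-2-ene, t-BuOH/H2O) would give 3-methylbutanoic acid F1. Steglich esterification of F1 with commercial 7-hydroxy-2H-chromen-2-one (umbelliferone, O=c1ccc2ccc(O)cc2o1) using DCC and DMAP in CH2Cl2 would give 2-oxo-2H-chromen-7-yl 3-methylbutanoate F2. Fries rearrangement in an AlCl3 melt at about 150 °C, which for 7-acyloxycoumarins delivers the acyl group mainly to C8, would give 7-hydroxy-8-(3-methylbutanoyl)-2H-chromen-2-one F3. O-Methylation (MeI, K2CO3, acetone, reflux) would then give 10.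

2. Step 5 (Riley oxidation). Enolisation of the twisted, doubly ortho-substituted aryl ketone may be slow, and once the diketone forms, further oxidation or dehydrogenation at the isopropyl methine and retention of selenium residues may erode the material. The fallback sets out from 10 and comes back at 11. Acid-catalysed alpha-nitrosation (tert-butyl nitrite, HCl, THF, 0 °C to rt) would give the alpha-oximino ketone 8-[2-(hydroxyimino)-3-methylbutanoyl]-7-methoxy-2H-chromen-2-one F4, as whichever oxime isomer forms, the geometry being of no consequence. Transoximation with aqueous formaldehyde and HCl would then release the diketone 11 without any oxidant that could touch the methine.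

3. Step 6 (enol ester formation). Acylation at carbon, enolate attack on the coumarin C4 of a second molecule, or base-induced migration of the acyl double bond out of conjugation may compete, and the enol ester may undergo acyl cleavage on work-up. The fallback sets out from 11 and comes back at 14. Soft enolisation (Me3SiCl, Et3N, NaI, MeCN, rt) would give the isolable silyl enol ether 7-methoxy-8-{3-methyl-2-[(trimethylsilyl)oxy]but-2-enoyl}-2H-chromen-2-one F5. CuCl-catalysed exchange of silyl for acyl with 12 in THF, with no base present, would then give 14 with loss of Me3SiCl.

Further compounds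
F1 | step 4 | 3-methylbutanoic acid | CC(C)CC(=O)O
F2 | step 4 | 2-oxo-2H-chromen-7-yl 3-methylbutanoate | CC(C)CC(=O)Oc1ccc2ccc(=O)oc2c1
F3 | step 4 | 7-hydroxy-8-(3-methylbutanoyl)-2H-chromen-2-one | CC(C)CC(=O)c1c(O)ccc2ccc(=O)oc12
F4 | step 5 | 8-[2-(hydroxyimino)-3-methylbutanoyl]-7-methoxy-2H-chromen-2-one | COc1ccc2ccc(=O)oc2c1C(=O)C(=NO)C(C)C
F5 | step 6 | 7-methoxy-8-{3-methyl-2-[(trimethylsilyl)oxy]but-2-enoyl}-2H-chromen-2-one | COc1ccc2ccc(=O)oc2c1C(=O)C(O[Si](C)(C)C)=C(C)C
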